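The runs come from a simulation for substances that don't exist, and the scatter is random.

| flask | substrate | catalyst | remark | time |
|---|---|---|---|---|
| ochre | 0.034 M | 1 mM | run made earlier |  |
| red | 0.075 M | 1 mM | run made earlier |  |
| grey | 0.050 M | 1.5 mM | run made earlier |  |
| flask | 0.050 M | 1.0 mM |  | 8.0 h |

| run | time / h | isomer of the product / % | target / % |
|---|---|---|---|
| ochre | 0.417 | 0 | 3 |
| ochre | 1.33 | 0 | 14 |
| ochre | 2.50 | 0 | 23 |
| ochre | 3.00 | 2 | 23 |
| ochre | 5.00 | 2 | 38 |
| ochre | 6.00 | 1 | 40 |
| ochre | 8.00 | 1 | 48 |
| red | 0.417 | 0 | 5 |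
| red | 1.33 | 1 | 14 |
| red | 2.50 | 2 | 19 |
| red | 3.00 | 0 | 22 |
| red | 5.00 | 2 | 38 |
| red | 6.00 | 1 | 41 |
| red | 8.00 | 3 | 52 |
| grey | 1.50 | 1 | 22 |
| grey | 3.00 | 1 | 34 |
| grey | 5.00 | 4 | 47 |
| grey | 6.00 | 2 | 52 |
| grey | 8.00 | 4 | 62 |

(standard deviation of a reading: 1.5 percentage points)



- ratio of isomer of the product to target at 8.0 min
- ratio of isomer of the product to target at 8.0 h

1. Begin with an easy reading: ochre and red differ 2.21-fold in substrate, yet give 48% and 52% target at 8.00 h, so treat the loss of substrate as a pseudo-first-order decay and ask next how its time constant goes with the catalyst.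

2. Note the oddity: grey carries 1.50 times ochre's catalyst, but at that time holds 1.29 times ochre's target.

3. Clear it on a logarithmic scale, where grey's loss of substrate is 1.60 times ochre's, and take as the clock the catalyst dose, charged [catalyst] times time; pooling the runs gives the half-dose, the dose that halves the substrate, 7.61 mM·h.

4. Apply it to the flask, whose dose of 8.00 mM·h leaves 48.3% substrate by my reckoning.

5. Pool the isomer readings at doses near this one, which gives a ratio of 0.0503; the early readings lie within the scatter, but I commit to isomer growing from target, with the ratio proportional to dose, which gives 8.38 × 10⁻⁴ at 8.0 min.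

6. Set beside this the forecast, 0.035 early and 0.05 late, which differs from my early figure: “I lean towards parallel formation”.

7. Read the flask: 0.00330 early and 0.0589 late, against my 8.38 × 10⁻⁴ and the forecast's 0.035 early.

    substrate + catalyst ⇌ target + catalyst, rate k1*[substrate]*[catalyst] forward; the back reaction follows from the equilibrium constant (K = 24.0, k = 163 /M/h)
    target + catalyst ⇌ isomer of the product + catalyst, rate k2*[catalyst]*[target] forward; the back reaction follows from the equilibrium constant (K = 0.0770, k = 54.5 /M/h)
    catalyst ⇌ dormant form (K = 0.777, k = 1.16 /h)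

The flask keeps 47% substrate, and a neighbour flask, at 4.0 × 10⁻⁴ M catalyst and a dose of 3.20 mM·h, reckons to 74.7% and stands at 74%. The catalyst relaxes towards its dormant form with a half-life of 0.261 h, longer than the early 8.0 min and far shorter than 8.0 h. In the flask, the catalyst stands at 61.5% after 0.800 h and at 56.3% after 8.00 h, with 43.7% as dormant form.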